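**Retrosynthetic overview**

1. The target is 2α-angeloyloxy-20-acetoxy-labda-7,14-diene-3α,13-diol; the two esters and the 2α,3α-diol are installed last, from a 3-ketone (C2 hydroxylation, axial-selective reduction, selective acylations).
2. Ring A is removed by a Robinson annulation retron (C1–C10 Michael, C4–C5 aldol, gem-dimethylation at C4, 1,2-reduction of the resulting 5,7-diene), which leaves ring B as a 2-cyclohexenone in which C5 is a ketone carbon.
3. Key disconnection (C9–C10 and C6–C7): ring B comes from methyl acetoacetate (C6, C5, C10, C20) and (2E,6R)-2,6-dimethyl-6-silyloxyocta-2,7-dienal (C7–C9, C11–C17), which is (R)-linalool after oxidation of its E-methyl group; linalool supplies C13.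
4. Enabling feature: with ring A absent and C5 at the ketone level, C6–C5(=O)–C10–C20(=O)O is a 1,3-dicarbonyl unit, so C10 (doubly activated) and C6 (enolisable methyl) pair with the β-carbon C9 and the formyl carbon C7 of the enal.
5. Ring order: ring B (step 3), then ring A (steps 4 and 5).

Key step: step 3

Remark: labdane numbering and α/β descriptors are used for all intermediates (C17 on C8, C20 on C10, side chain C11–C16).
Assumption: the cinchona-derived primary amine is taken to shield one iminium face; it is used as the pseudo-enantiomer that leads to the 9S adduct.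

**Route**

Step 1
Reactants: 1 (R)-(−)-linalool
Product: 2 (3R)-3,7-dimethyl-3-(triethylsilyloxy)octa-1,6-diene
Conditions: Et3SiOTf, 2,6-lutidine, CH2Cl2, −78 to 0 °C
Reagents that add atoms: triethylsilyl trifluoromethanesulfonate, CC[Si](CC)(CC)OS(=O)(=O)C(F)(F)F
Why: Silyl ether protection of the tertiary allylic alcohol, needed so that the oxygen cannot close onto C9 (oxa-Michael) in step 3; no stereocenter is touched.

Step 2
Reactants: 2 (3R)-3,7-dimethyl-3-(triethylsilyloxy)octa-1,6-diene
Product: 3 (2E,6R)-2,6-dimethyl-6-(triethylsilyloxy)octa-2,7-dienal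
Conditions: SeO2 (1.1 equiv), pyridine (cat.), dioxane, 70 °C
Reagents that add atoms: selenium dioxide, O=[Se]=O
Why: SeO2 allylic oxidation (ene reaction, then [2,3]-sigmatropic shift) attacks the E-methyl group of the trisubstituted olefin and should carry it on to the (E)-enal, while the vinyl group has no allylic hydrogen.

Step 3
Reactants: 3 (2E,6R)-2,6-dimethyl-6-(triethylsilyloxy)octa-2,7-dienal; 4 methyl acetoacetate
Product: 6 methyl 5-methyl-6-[(3R)-3-methyl-3-(triethylsilyloxy)pent-4-enyl]-2-oxocyclohex-3-ene-1-carboxylate (ring B enone; 9S; 8α-methyl and 10α-ester as the expected all-trans isomer), via keto aldehyde Michael adduct 5 (not isolated)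
Conditions: 9-amino-9-deoxy-epi-quinine or 9-amino-9-deoxy-epi-quinidine (20 mol %, pseudo-enantiomer chosen for the configuration of 5), 2-fluorobenzoic acid (40 mol %), toluene, 25 °C; then pyrrolidine, AcOH (20 mol % each), 40 °C
Reagents that add atoms: none
Why: Proposed new method: the primary amine condenses with the α-branched enal to an iminium ion, the enol of methyl acetoacetate adds to C9 (Michael, C9–C10), the enamine is protonated at C8 and hydrolysed to keto aldehyde 5, and the methyl ketone carbon C6 then adds to the formyl carbon C7 with loss of water (C6–C7). The closest known reaction type is the amine-catalysed Michael/aldol-condensation annulation ([3+3], Robinson-type) of β-keto esters with β-substituted enals, together with primary-amine iminium activation of α-branched enals; the combination on an α-methyl enal is the unproven element. Ring B is closed by a 6-(enolexo)-exo-trig aldol addition followed by dehydration, and no other ring size is accessible from 5. C9 is set by the catalyst (facial shielding of the iminium ion), whereas C8 (γ to the enone carbonyl) and C10 (between two carbonyls) are epimerisable and should settle trans to the C9 chain; C8 is erased in step 6 and C10 is set again in step 4. The step needs 1,4- over 1,2-addition (secured by iminium activation and by the α-methyl group next to the formyl carbon), catalyst control at C9 (the C13 centre is too remote to interfere) and survival of the allylic silyl ether (weakly acidic medium).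

Step 4
Reactants: 6 ring B enone; 7 methyl vinyl ketone
Product: 8 methyl 5-methyl-6-[(3R)-3-methyl-3-(triethylsilyloxy)pent-4-enyl]-2-oxo-1-(3-oxobutyl)cyclohex-3-ene-1-carboxylate (C10 quaternary, ester β, 3-oxobutyl chain α)
Conditions: DABCO (10 mol %), CH2Cl2, 0 to 25 °C
Reagents that add atoms: none
Why: Base-catalysed Michael addition of the cyclic β-keto ester, in which the planar C10 enolate should be attacked anti to the neighbouring C9 chain, placing C1 α and the ester carbon C20 β (cis to C11).

Step 5
Reactants: 8 Michael adduct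
Product: 9 methyl 18,19-dinor-3-oxo-13-(triethylsilyloxy)labda-4,6,14-trien-20-oate (8α-methyl, 13R)
Conditions: pyrrolidine, AcOH (0.5 equiv each), toluene, 80 °C
Reagents that add atoms: none
Why: Enamine-mediated intramolecular aldol condensation (second half of the Robinson annulation) closes ring A through C4–C5, the amine conditions avoiding enolate attack on the angular ester; no new stereocenter is formed.

Step 6
Reactants: 9 linear dienone
Product: 10 methyl (13R)-3-oxo-13-(triethylsilyloxy)labda-5,7,14-trien-20-oate
Conditions: t-BuOK (3 equiv), t-BuOH–THF, 0 °C; MeI (6 equiv), 0 to 25 °C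
Reagents that add atoms: iodomethane, CI
Why: Thermodynamic deprotonation at C8 gives the extended trienolate, which is methylated twice at C4 (deconjugative α,α-dialkylation as practised on steroidal 4,6-dien-3-ones), moving the unsaturation into the 5,7-diene and erasing the C8 stereocenter.

Step 7
Reactants: 10 5,7-dien-3-one ester
Product: 11 (13R)-13-(triethylsilyloxy)labda-7,14-diene-3β,20-diol
Conditions: Li (excess), NH3(l)–THF, t-BuOH, −78 to −33 °C; NH4Cl
Reagents that add atoms: none
Why: Dissolving-metal (Birch-type) reduction should reduce the homoannular 5,7-diene 1,2 with protonation of C5 on the α face (trans fusion, as for steroidal 5,7-dienes going to 5α-7-enes), and reduce the ketone and the ester to alcohols (Bouveault–Blanc type) while leaving the isolated vinyl group.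

Step 8
Reactants: 11 diol
Product: 12 (13R)-20-(tert-butyldimethylsilyloxy)-13-(triethylsilyloxy)labda-7,14-dien-3β-ol
Conditions: TBSCl, imidazole, DMF, 0 °C
Reagents that add atoms: tert-butyldimethylsilyl chloride, CC(C)(C)[Si](C)(C)Cl
Why: Silylation should discriminate the primary C20 hydroxyl from the secondary C3 hydroxyl flanked by the gem-dimethyl group.

Step 9
Reactants: 12 C3 alcohol
Product: 13 (13R)-20-(tert-butyldimethylsilyloxy)-13-(triethylsilyloxy)labda-7,14-dien-3-one
Conditions: DMP (1,1,1-triacetoxy-1,1-dihydro-1,2-benziodoxol-3(1H)-one), pyridine, CH2Cl2, 0 to 25 °C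
Reagents that add atoms: none
Why: Buffered periodinane oxidation of the secondary alcohol, compatible with both silyl ethers and both olefins.

Step 10
Reactants: 13 3-ketone
Product: 14 (13R)-20-(tert-butyldimethylsilyloxy)-2α-hydroxy-13-(triethylsilyloxy)labda-7,14-dien-3-one
Conditions: KN(SiMe3)2, THF, −78 °C; 2-(phenylsulfonyl)-3-phenyloxaziridine, −78 °C; aq. NH4Cl
Reagents that add atoms: 2-(phenylsulfonyl)-3-phenyloxaziridine, O=S(=O)(N1OC1c1ccccc1)c1ccccc1
Why: Enolate oxidation with an N-sulfonyloxaziridine, where only C2 can enolise (C4 is quaternary) and the reagent should approach the α face, away from the axial C20 group, giving the equatorial 2α-alcohol (also the thermodynamic epimer).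

Step 11
Reactants: 14 2α-hydroxy ketone
Product: 15 (13R)-20-(tert-butyldimethylsilyloxy)-13-(triethylsilyloxy)labda-7,14-diene-2α,3α-diol
Conditions: LiBH(s-Bu)3 (2.2 equiv), THF, −78 °C
Reagents that add atoms: none
Why: The bulky hydride should attack the 4,4-dimethyl-3-ketone along the equatorial trajectory (steric approach control), giving the axial 3α-alcohol cis to the 2α-hydroxyl.

Step 12
Reactants: 15 2α,3α-diol
Product: 16 (13R)-2α-angeloyloxy-20-(tert-butyldimethylsilyloxy)-13-(triethylsilyloxy)labda-7,14-dien-3α-ol
Conditions: angelic acid, 2,4,6-trichlorobenzoyl chloride, Et3N, toluene, 25 °C; then 15, 80 °C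
Reagents that add atoms: angelic acid, C/C=C(/C)C(=O)O
Why: Yamaguchi-type mixed-anhydride esterification run without DMAP (to avoid angelate-to-tiglate isomerisation) should acylate the equatorial C2 hydroxyl, the axial C3 hydroxyl next to C4 being far slower.

Step 13
Reactants: 16 bis-silyl ether
Product: 17 (13R)-2α-angeloyloxylabda-7,14-diene-3α,13,20-triol
Conditions: HF·pyridine, pyridine, THF, 0 to 25 °C
Reagents that add atoms: none
Why: Buffered fluoride desilylation removes the primary and the tertiary silyl ether without the base that would promote acyl migration to C3.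

Step 14
Reactants: 17 triol
Product: 18 (13R)-20-acetoxy-2α-angeloyloxylabda-7,14-diene-3α,13-diol (target)
Conditions: Ac2O (1.2 equiv), pyridine, CH2Cl2, 0 °C
Reagents that add atoms: acetic anhydride, CC(=O)OC(C)=O
Why: Acetylation should take the primary C20 alcohol in preference to the hindered axial C3 and the tertiary C13 hydroxyls.

**Compound list**

1 | (R)-(−)-linalool | C=C[C@](C)(O)CCC=C(C)C | starting material
2 | (3R)-3,7-dimethyl-3-(triethylsilyloxy)octa-1,6-diene | C=C[C@](C)(O[Si](CC)(CC)CC)CCC=C(C)C | intermediate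
3 | (2E,6R)-2,6-dimethyl-6-(triethylsilyloxy)octa-2,7-dienal | C=C[C@](C)(O[Si](CC)(CC)CC)CC/C=C(\C)C=O | intermediate
4 | methyl acetoacetate | CC(=O)CC(=O)OC | starting material
5 | methyl 2-acetyl-4-methyl-3-[(3R)-3-methyl-3-(triethylsilyloxy)pent-4-enyl]-5-oxopentanoate (9S; C8 and C10 epimers) | C=C[C@](C)(O[Si](CC)(CC)CC)CC[C@@H](C(C)C=O)C(C(C)=O)C(=O)OC | intermediate
6 | methyl 5-methyl-6-[(3R)-3-methyl-3-(triethylsilyloxy)pent-4-enyl]-2-oxocyclohex-3-ene-1-carboxylate (9S, all-trans) | C=C[C@](C)(O[Si](CC)(CC)CC)CC[C@H]1[C@H](C)C=CC(=O)[C@@H]1C(=O)OC | intermediate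
7 | methyl vinyl ketone | C=CC(C)=O | starting material
8 | methyl 5-methyl-6-[(3R)-3-methyl-3-(triethylsilyloxy)pent-4-enyl]-2-oxo-1-(3-oxobutyl)cyclohex-3-ene-1-carboxylate | C=C[C@](C)(O[Si](CC)(CC)CC)CC[C@H]1[C@H](C)C=CC(=O)[C@@]1(CCC(C)=O)C(=O)OC | intermediate
9 | methyl 18,19-dinor-3-oxo-13-(triethylsilyloxy)labda-4,6,14-trien-20-oate | C=C[C@](C)(O[Si](CC)(CC)CC)CC[C@H]1[C@H](C)C=CC2=CC(=O)CC[C@]12C(=O)OC | intermediate
10 | methyl (13R)-3-oxo-13-(triethylsilyloxy)labda-5,7,14-trien-20-oate | C=C[C@](C)(O[Si](CC)(CC)CC)CC[C@H]1C(C)=CC=C2C(C)(C)C(=O)CC[C@]12C(=O)OC | intermediate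
11 | (13R)-13-(triethylsilyloxy)labda-7,14-diene-3β,20-diol | C=C[C@](C)(O[Si](CC)(CC)CC)CC[C@H]1C(C)=CC[C@H]2C(C)(C)[C@@H](O)CC[C@]12CO | intermediate
12 | (13R)-20-(tert-butyldimethylsilyloxy)-13-(triethylsilyloxy)labda-7,14-dien-3β-ol | C=C[C@](C)(O[Si](CC)(CC)CC)CC[C@H]1C(C)=CC[C@H]2C(C)(C)[C@@H](O)CC[C@]12CO[Si](C)(C)C(C)(C)C | intermediate
13 | (13R)-20-(tert-butyldimethylsilyloxy)-13-(triethylsilyloxy)labda-7,14-dien-3-one | C=C[C@](C)(O[Si](CC)(CC)CC)CC[C@H]1C(C)=CC[C@H]2C(C)(C)C(=O)CC[C@]12CO[Si](C)(C)C(C)(C)C | intermediate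
14 | (13R)-20-(tert-butyldimethylsilyloxy)-2α-hydroxy-13-(triethylsilyloxy)labda-7,14-dien-3-one | C=C[C@](C)(O[Si](CC)(CC)CC)CC[C@H]1C(C)=CC[C@H]2C(C)(C)C(=O)[C@H](O)C[C@]12CO[Si](C)(C)C(C)(C)C | intermediate
15 | (13R)-20-(tert-butyldimethylsilyloxy)-13-(triethylsilyloxy)labda-7,14-diene-2α,3α-diol | C=C[C@](C)(O[Si](CC)(CC)CC)CC[C@H]1C(C)=CC[C@H]2C(C)(C)[C@H](O)[C@H](O)C[C@]12CO[Si](C)(C)C(C)(C)C | intermediate
16 | (13R)-2α-angeloyloxy-20-(tert-butyldimethylsilyloxy)-13-(triethylsilyloxy)labda-7,14-dien-3α-ol | C=C[C@](C)(O[Si](CC)(CC)CC)CC[C@H]1C(C)=CC[C@H]2C(C)(C)[C@H](O)[C@H](OC(=O)/C(C)=C\C)C[C@]12CO[Si](C)(C)C(C)(C)C | intermediate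
17 | (13R)-2α-angeloyloxylabda-7,14-diene-3α,13,20-triol | C=C[C@](C)(O)CC[C@H]1C(C)=CC[C@H]2C(C)(C)[C@H](O)[C@H](OC(=O)/C(C)=C\C)C[C@]12CO | intermediate
18 | (2R,3S,5R,9S,10S,13R)-20-acetoxy-2α-angeloyloxylabda-7,14-diene-3α,13-diol | C=C[C@](C)(O)CC[C@H]1C(C)=CC[C@H]2C(C)(C)[C@H](O)[C@H](OC(=O)/C(C)=C\C)C[C@]12COC(C)=O | target

**Totals and risks**

Total step count: 14. Longest linear sequence: 14 steps (1 to 18).

Steps most likely to fail:

1. Step 3 (Proposed new method). The α-methyl group may slow iminium formation, so that 1,2-condensation at the formyl group, capture of the primary amine by the β-keto ester as an enamino ester, or poor facial selectivity at C9 take over. Fallback with known reaction types, in which the C8–C9 bond is made under enamine control instead: the route leaves from 2 and comes back at 6. Ozonolysis of the electron-rich trisubstituted olefin of 2 (one equivalent of O3, CH2Cl2–pyridine, −78 °C, then Me2S) should give (R)-4-methyl-4-(triethylsilyloxy)hex-5-enal F1. Knoevenagel condensation of F1 with 4 (piperidine, AcOH) should give methyl 2-acetyl-6-methyl-6-(triethylsilyloxy)octa-2,7-dienoate F2. Michael addition of propanal to F2, catalysed by the enantiomer of α,α-diphenylprolinol trimethylsilyl ether that leads to 9S, should give 5, which is closed to 6 with pyrrolidine/AcOH as in step 3.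

2. Step 7. The diene may be reduced 1,4 instead of 1,2, C5 may be protonated from the β face, or the hindered ester may be reduced incompletely. Fallback that replaces electron transfer by hydrogen-atom transfer, leaving from 10 and coming back at 11: LiAlH4 (THF, 0 °C) should reduce ketone and ester to the diene diol (13R)-13-(triethylsilyloxy)labda-5,7,14-triene-3β,20-diol F3. Radical hydrogenation of F3 (Mn(dpm)3, PhSiH3, t-BuOOH, i-PrOH, 25 °C) should deliver hydrogen to C5 and then to C6 of the conjugated diene, giving the more stable trans-fused 7-ene 11, with the hindered monosubstituted vinyl group reacting more slowly.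

3. Step 11. Hydride may be delivered axially, giving the 3β-alcohol (trans-diol). Fallback that replaces substrate control by reagent control, leaving from 14 and coming back at 15: silylation of the C2 hydroxyl (Me3SiCl, imidazole) should give the 2α-trimethylsilyloxy ketone F4. CBS reduction of F4 (the enantiomer of 2-methyl-CBS-oxazaborolidine that delivers hydride to the β face, with the CMe2 carbon as the large group; catecholborane, −40 °C) should give the 3α-alcohol F5. K2CO3 in MeOH then removes the trimethylsilyl group of F5 and returns 15.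

**Further compounds**

F1 | step 3 | (R)-4-methyl-4-(triethylsilyloxy)hex-5-enal | C=C[C@](C)(O[Si](CC)(CC)CC)CCC=O
F2 | step 3 | methyl (6R)-2-acetyl-6-methyl-6-(triethylsilyloxy)octa-2,7-dienoate (E/Z mixture) | C=C[C@](C)(O[Si](CC)(CC)CC)CCC=C(C(C)=O)C(=O)OC
F3 | step 7 | (13R)-13-(triethylsilyloxy)labda-5,7,14-triene-3β,20-diol | C=C[C@](C)(O[Si](CC)(CC)CC)CC[C@H]1C(C)=CC=C2C(C)(C)[C@@H](O)CC[C@]12CO
F4 | step 11 | (13R)-20-(tert-butyldimethylsilyloxy)-13-(triethylsilyloxy)-2α-(trimethylsilyloxy)labda-7,14-dien-3-one | C=C[C@](C)(O[Si](CC)(CC)CC)CC[C@H]1C(C)=CC[C@H]2C(C)(C)C(=O)[C@H](O[Si](C)(C)C)C[C@]12CO[Si](C)(C)C(C)(C)C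
F5 | step 11 | (13R)-20-(tert-butyldimethylsilyloxy)-13-(triethylsilyloxy)-2α-(trimethylsilyloxy)labda-7,14-dien-3α-ol | C=C[C@](C)(O[Si](CC)(CC)CC)CC[C@H]1C(C)=CC[C@H]2C(C)(C)[C@H](O)[C@H](O[Si](C)(C)C)C[C@]12CO[Si](C)(C)C(C)(C)C
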